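**Strategy.** The target is cut at the four C–C bonds that join each tetrasubstituted ring C=C (the two carbons shared by a cyclohexenone and its pyran) to the ketone carbon and to the carbinol carbon of that cyclohexenone. These bonds form in one two-directional Diels–Alder reaction of two C≡C units with two 1-acetoxy-4-silyloxybutadienes, which builds both carbocycles and places a cis pair of oxygens on each. The precursor is a C2-symmetric diynedial whose chain CH3–CH(O)–CH–CH–CH(O)–CH3 (the future pyran CH(CH3)–O and bridge CH carbons) is the oxidative dimer of (R)-3-hydroxybutanoate. Epoxidation, pyran closure and a γ,γ′ C–C coupling then close the cage.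

Key step: step 6

Remark: (1E,3E)-buta-1,3-diene-1,4-diyl diacetate is taken to be purchasable; the alkyne termini are carried as aldehydes, because an ynal should react below the temperature at which the adduct aromatises and the resulting enal can be reduced by NaBH4/CeCl3 without loss of the acetate.

Step 1
Reactants: 1 methyl (R)-3-hydroxybutanoate (two molecules)
Product: 3 dimethyl (2R,3R)-2,3-bis[(1R)-1-hydroxyethyl]butanedioate, via dilithium alkoxide enolate 2 (not isolated)
Conditions: LiN(i-Pr)2 (2.1 equiv), THF, −78 → −20 °C; Cu(O2CCH(C2H5)C4H9)2 (1.0 equiv), −78 → 0 °C; cold aq. NH4Cl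
Reagents that add atoms: none
Why: Oxidative homocoupling of an ester enolate (one-electron oxidation by divalent copper) applied to the Fráter–Seebach dianion: in the lithium chelate each reacting carbon should bond on the face opposite the C3 methyl group, so both new stereocentres are anti to their carbinols and the C2-symmetric (2R,3R) diester should predominate, while cold work-up and immediate silylation forestall γ-lactonisation.

Step 2
Reactants: 3 dimethyl (2R,3R)-2,3-bis[(1R)-1-hydroxyethyl]butanedioate
Product: 4 dimethyl (2R,3R)-2,3-bis[(1R)-1-(triethylsilyloxy)ethyl]butanedioate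
Conditions: TESOTf, 2,6-lutidine, CH2Cl2, −78 °C
Reagents that add atoms: triethylsilyl triflate, CC[Si](CC)(CC)OS(=O)(=O)C(F)(F)F
Why: Silyl ether formation with the triflate at low temperature is fast enough to outrun lactonisation and creates no stereocentre.

Step 3
Reactants: 4 dimethyl (2R,3R)-2,3-bis[(1R)-1-(triethylsilyloxy)ethyl]butanedioate
Product: 6 (3S,4S)-3,4-bis[(1R)-1-(triethylsilyloxy)ethyl]hexa-1,5-diyne, via dialdehyde 5 (not isolated)
Conditions: i-Bu2AlH (2.1 equiv), CH2Cl2, −78 °C; then MeOH, K2CO3, dimethyl (1-diazo-2-oxopropyl)phosphonate, −78 °C → rt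
Reagents that add atoms: dimethyl (1-diazo-2-oxopropyl)phosphonate, COP(=O)(OC)C(=[N+]=[N-])C(C)=O
Why: Semi-reduction of the β-silyloxy esters stops at the tetrahedral aluminium hemiacetal at −78 °C, and the aldehydes released by methanol are homologated in the same flask by the Ohira–Bestmann (Seyferth–Gilbert) reaction under carbonate conditions that normally leave α-stereocentres untouched.

Step 4
Reactants: 6 (3S,4S)-3,4-bis[(1R)-1-(triethylsilyloxy)ethyl]hexa-1,5-diyne
Product: 8 (4S,5S)-4,5-bis[(1R)-1-(triethylsilyloxy)ethyl]octa-2,6-diynedial, via dilithium diacetylide 7 (not isolated)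
Conditions: n-BuLi (2.2 equiv), THF, −78 °C; DMF; inverse quench into aq. KH2PO4, 0 °C
Reagents that add atoms: N,N-dimethylformamide, CN(C)C=O
Why: Formylation of lithium acetylides with DMF, with release of the hemiaminal salt into phosphate buffer, is the standard route to ynals, and the propargylic stereocentres are not deprotonated at −78 °C.

Step 5
Reactants: 9 (1E,3E)-buta-1,3-diene-1,4-diyl diacetate
Product: 11 (1E,3E)-4-(tert-butyldimethylsilyloxy)buta-1,3-dien-1-yl acetate, via lithium dienolate 10 (not isolated)
Conditions: MeLi (2.0 equiv), THF, −78 °C; then TBSCl, DMPU, −78 → 0 °C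
Reagents that add atoms: tert-butyldimethylsilyl chloride, CC(C)(C)[Si](C)(C)Cl
Why: Cleavage of one enol acetate by methyllithium gives the lithium dienolate with retention of alkene geometry (the anionic product resists a second cleavage), and O-silylation then should give the mixed (1E,3E)-diene.

Step 6
Reactants: 8 (4S,5S)-4,5-bis[(1R)-1-(triethylsilyloxy)ethyl]octa-2,6-diynedial; 11 (1E,3E)-4-(tert-butyldimethylsilyloxy)buta-1,3-dien-1-yl acetate (two molecules)
Product: 12 (2R,3S,4S,5R)-3,4-bis[(3R,6S)-6-acetoxy-3-(tert-butyldimethylsilyloxy)-2-formylcyclohexa-1,4-dien-1-yl]-2,5-bis(triethylsilyloxy)hexane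
Conditions: 11 (5 equiv), toluene, BHT (cat.), 60 °C, dark, base-washed glassware
Reagents that add atoms: none
Why: Each ynal unit (LUMO) and one molecule of the electron-rich diene (HOMO) combine in a concerted but asynchronous, suprafacial [4+2] cycloaddition in which the bond from the acetoxy-bearing terminus to the spine-bearing alkyne carbon is the more advanced. The closest known reaction type is the thermal Diels–Alder addition of alkynals and alkynoates to 1-acyloxy- and 1-silyloxybutadienes, which delivers cyclohexa-1,4-dienes. Each of the two carbocycles is closed by an intermolecular [4+2] annulation, its two new σ bonds (C1–C6 and C2–C3 of the cyclohexadiene) forming on one face of the s-cis diene. C3 and C6 of each ring become cis because the (1E,3E) geometry is transferred suprafacially, and their absolute sense is controlled by the adjacent propargylic stereocentre, which should react through the staggered rotamer that places the other half of the spine anti to the forming C1–C6 bond, the CH(CH3)OTES group on the flank remote from the diene and the hydrogen under the diene. The step needs regioselectivity, secured by the silyloxy group as the stronger donor (its remote terminus bonds to the β-carbon of the ynal, so OTBS ends up next to the formyl-bearing carbon), and facial selectivity at both ends, which rests only on this conformational bias of the C2-symmetric spine and is the main uncertainty of the route. The formyl-activated alkyne should react at a temperature at which the adduct does not aromatise, since its acetoxy group is trans to the C3 hydrogen and its silyloxy group trans to the C6 hydrogen, so that no syn 1,4-elimination is available.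

Step 7
Reactants: 12 bis(cyclohexa-1,4-diene) dialdehyde
Product: 13 bis-epoxide of 12 (each C4=C5 bond an oxirane on the face opposite OAc and OTBS)
Conditions: DMDO, acetone/CH2Cl2, −20 → 0 °C
Reagents that add atoms: dimethyldioxirane, CC1(C)OO1
Why: Neutral dioxirane epoxidation should attack only the cis-disubstituted C4=C5 bond (C1=C2 is tetrasubstituted and conjugated to the formyl group) from the face opposite the two allylic oxygen substituents, so the new oxirane carbons are set trans to OAc and OTBS by steric shielding, and the epoxide removes the possibility of aromatisation.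

Step 8
Reactants: 13 bis-epoxide dialdehyde
Product: 15 tetraol (two primary allylic and two secondary hydroxyls), via bis(allylic alcohol) 14 (not isolated)
Conditions: NaBH4, CeCl3·7H2O, MeOH, −40 °C; then acetone, PPTS, 0 °C → rt
Reagents that add atoms: none
Why: Luche reduction gives the primary allylic alcohols by 1,2-addition without touching acetate or epoxide, and pyridinium tosylate in methanol then removes the secondary triethylsilyl ethers selectively beside the more hindered tert-butyldimethylsilyl ethers; no stereocentre is formed.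

Step 9
Reactants: 15 tetraol
Product: 16 4,4′-linked bis(3-methyl-hexahydro-1H-isochromene) diacetate (5-OAc, 6,7-epoxide, 8-OTBS in each half)
Conditions: PPh3, DIAD, THF, 0 °C → rt
Reagents that add atoms: none
Why: Mitsunobu cyclodehydration, in which the primary allylic hydroxyl is activated as the oxyphosphonium salt and displaced by the secondary hydroxyl in a 6-exo-tet closure, so the CH(CH3)–O stereocentre keeps its configuration.

Step 10
Reactants: 16 bis-pyran diacetate
Product: 17 bis-pyran diol (5-OH in each half)
Conditions: K2CO3, MeOH, 0 °C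
Reagents that add atoms: none
Why: Base-catalysed transesterification removes the acetates while silyl ethers, epoxides and the allylic ethers stay intact, and the low temperature limits epoxide migration.

Step 11
Reactants: 17 bis-pyran diol
Product: 18 bis(epoxy enone) (5-oxo in each half)
Conditions: Dess–Martin periodinane, NaHCO3, CH2Cl2, 0 °C → rt
Reagents that add atoms: none
Why: Dess–Martin oxidation of the allylic epoxy alcohols under buffered conditions should give the epoxy enones without epimerisation, and the carbinol stereocentre at C5 disappears.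

Step 12
Reactants: 18 bis(epoxy enone)
Product: 19 bis(trimethylsilyl dienol ether) (C5-OTMS, C4a=C5 and C1=C8a double bonds in each half)
Conditions: TMSOTf, Et3N, CH2Cl2, −78 → 0 °C; non-aqueous work-up, used crude
Reagents that add atoms: trimethylsilyl triflate, C[Si](C)(C)OS(=O)(=O)C(F)(F)F
Why: Soft enolisation of the enone (O-silylation, then γ-deprotonation by the amine) gives the linear silyl dienol ether, the pyran OCH2 being deprotonated in preference to the ring CH(OTBS), which is tertiary and flanked by the silyl ether and the epoxide.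

Step 13
Reactants: 19 bis(trimethylsilyl dienol ether)
Product: 21 bis(tert-butyldimethylsilyl) ether of epoxytwinol A, via γ-bromo enone 20 (not isolated)
Conditions: NBS (1.0 equiv), CH2Cl2, −78 °C; then AgOTf (AgO3SCF3), 2,6-di-tert-butyl-4-methylpyridine, −78 → −20 °C
Reagents that add atoms: none
Why: γ-Bromination of one silyl dienol ether gives an allylic α-bromo ether, whose silver-promoted ionisation forms a cyclic oxocarbenium ion that is attacked by the γ-carbon of the second silyl dienol ether (vinylogous Mukaiyama-type alkylation, known for dienoxysilanes and cyclic α-halo ethers); the α-carbons are fully substituted, and the two new O–CH stereocentres are fixed by the cage, since the bond can only form on the pyran face that already carries the CH–CH bridge.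

Step 14
Reactants: 21 bis(tert-butyldimethylsilyl) ether of epoxytwinol A
Product: 22 epoxytwinol A
Conditions: HF·pyridine, pyridine, THF, 0 °C
Reagents that add atoms: none
Why: Fluoride-mediated cleavage of the two secondary silyl ethers under buffered conditions is compatible with epoxy enones and creates no stereocentre.

**Compound list**

1 | methyl (R)-3-hydroxybutanoate | C[C@@H](O)CC(=O)OC | starting material
2 | dilithium alkoxide enolate of 1 (enolate O–Li cis to C3) | C[C@@H]([O-])/C=C(/OC)[O-].[Li+].[Li+] | intermediate
3 | dimethyl (2R,3R)-2,3-bis[(1R)-1-hydroxyethyl]butanedioate | COC(=O)[C@@H]([C@@H](C)O)[C@H]([C@@H](C)O)C(=O)OC | intermediate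
4 | dimethyl (2R,3R)-2,3-bis[(1R)-1-(triethylsilyloxy)ethyl]butanedioate | COC(=O)[C@@H]([C@@H](C)O[Si](CC)(CC)CC)[C@H]([C@@H](C)O[Si](CC)(CC)CC)C(=O)OC | intermediate
5 | (2R,3R)-2,3-bis[(1R)-1-(triethylsilyloxy)ethyl]butanedial | O=C[C@@H]([C@@H](C)O[Si](CC)(CC)CC)[C@H]([C@@H](C)O[Si](CC)(CC)CC)C=O | intermediate
6 | (3S,4S)-3,4-bis[(1R)-1-(triethylsilyloxy)ethyl]hexa-1,5-diyne | C#C[C@@H]([C@@H](C)O[Si](CC)(CC)CC)[C@H]([C@@H](C)O[Si](CC)(CC)CC)C#C | intermediate
7 | dilithium diacetylide of 6 | [Li+].[Li+].[C-]#C[C@@H]([C@@H](C)O[Si](CC)(CC)CC)[C@H]([C@@H](C)O[Si](CC)(CC)CC)C#[C-] | intermediate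
8 | (4S,5S)-4,5-bis[(1R)-1-(triethylsilyloxy)ethyl]octa-2,6-diynedial | O=CC#C[C@@H]([C@@H](C)O[Si](CC)(CC)CC)[C@H]([C@@H](C)O[Si](CC)(CC)CC)C#CC=O | intermediate
9 | (1E,3E)-buta-1,3-diene-1,4-diyl diacetate | CC(=O)O/C=C/C=C/OC(C)=O | starting material
10 | lithium (1E,3E)-4-acetoxybuta-1,3-dien-1-olate | CC(=O)O/C=C/C=C/[O-].[Li+] | intermediate
11 | (1E,3E)-4-(tert-butyldimethylsilyloxy)buta-1,3-dien-1-yl acetate | CC(=O)O/C=C/C=C/O[Si](C)(C)C(C)(C)C | intermediate
12 | (2R,3S,4S,5R)-3,4-bis[(3R,6S)-6-acetoxy-3-(tert-butyldimethylsilyloxy)-2-formylcyclohexa-1,4-dien-1-yl]-2,5-bis(triethylsilyloxy)hexane | O=CC3=C([C@@H](OC(C)=O)C=C[C@H]3O[Si](C)(C)C(C)(C)C)[C@@H]([C@@H](C)O[Si](CC)(CC)CC)[C@H]([C@@H](C)O[Si](CC)(CC)CC)C3=C(C=O)[C@H](O[Si](C)(C)C(C)(C)C)C=C[C@@H]3OC(C)=O | intermediate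
13 | bis-epoxide of 12: each ring C4=C5 is an oxirane trans to the C3-OTBS and C6-OAc groups; CHO groups and TES ethers unchanged | O=CC3=C([C@@H](OC(C)=O)[C@@H]4O[C@@H]4[C@H]3O[Si](C)(C)C(C)(C)C)[C@@H]([C@@H](C)O[Si](CC)(CC)CC)[C@H]([C@@H](C)O[Si](CC)(CC)CC)C3=C(C=O)[C@H](O[Si](C)(C)C(C)(C)C)[C@H]4O[C@H]4[C@@H]3OC(C)=O | intermediate
14 | 13 with both CHO groups reduced to CH2OH | OCC3=C([C@@H](OC(C)=O)[C@@H]4O[C@@H]4[C@H]3O[Si](C)(C)C(C)(C)C)[C@@H]([C@@H](C)O[Si](CC)(CC)CC)[C@H]([C@@H](C)O[Si](CC)(CC)CC)C3=C(CO)[C@H](O[Si](C)(C)C(C)(C)C)[C@H]4O[C@H]4[C@@H]3OC(C)=O | intermediate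
15 | tetraol: 14 without the two triethylsilyl groups | OCC3=C([C@@H](OC(C)=O)[C@@H]4O[C@@H]4[C@H]3O[Si](C)(C)C(C)(C)C)[C@@H]([C@@H](C)O)[C@H]([C@@H](C)O)C3=C(CO)[C@H](O[Si](C)(C)C(C)(C)C)[C@H]4O[C@H]4[C@@H]3OC(C)=O | intermediate
16 | 4,4′-linked bis(3-methyl-3,4,5,6,7,8-hexahydro-1H-isochromene): in each half 5-OAc, 6,7-epoxide trans to O5 and O8, 8-OTBS, 3-methyl trans to the C4–C4′ bond | C[C@H]1OCC3=C([C@@H](OC(C)=O)[C@@H]4O[C@@H]4[C@H]3O[Si](C)(C)C(C)(C)C)[C@@H]1[C@H]1C3=C([C@H](O[Si](C)(C)C(C)(C)C)[C@H]4O[C@H]4[C@@H]3OC(C)=O)CO[C@@H]1C | intermediate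
17 | 16 with both acetates replaced by hydroxyl (5-OH) | C[C@H]1OCC3=C([C@@H](O)[C@@H]4O[C@@H]4[C@H]3O[Si](C)(C)C(C)(C)C)[C@@H]1[C@H]1C3=C([C@H](O[Si](C)(C)C(C)(C)C)[C@H]4O[C@H]4[C@@H]3O)CO[C@@H]1C | intermediate
18 | bis(epoxy enone): 17 with both C5 carbinols oxidised to ketones | C[C@H]1OCC3=C(C(=O)[C@@H]4O[C@@H]4[C@H]3O[Si](C)(C)C(C)(C)C)[C@@H]1[C@H]1C3=C([C@H](O[Si](C)(C)C(C)(C)C)[C@H]4O[C@H]4C3=O)CO[C@@H]1C | intermediate
19 | bis(trimethylsilyl dienol ether) of 18: C5-OTMS, C4a=C5 and C1=C8a double bonds in each half | C[C@H]1OC=C3C(=C(O[Si](C)(C)C)[C@@H]4O[C@@H]4[C@H]3O[Si](C)(C)C(C)(C)C)[C@@H]1[C@H]1C=3C([C@H](O[Si](C)(C)C(C)(C)C)[C@H]4O[C@H]4C3O[Si](C)(C)C)=CO[C@@H]1C | intermediate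
20 | mono-γ-bromo enone: one half is the 1-bromo enone (configuration at C–Br undefined), the other half still the silyl dienol ether | C[C@H]1OC(Br)C3=C(C(=O)[C@@H]4O[C@@H]4[C@H]3O[Si](C)(C)C(C)(C)C)[C@@H]1[C@H]1C=3C([C@H](O[Si](C)(C)C(C)(C)C)[C@H]4O[C@H]4C3O[Si](C)(C)C)=CO[C@@H]1C | intermediate
21 | epoxytwinol A bis(tert-butyldimethylsilyl) ether (C1–C1′ bond formed) | C[C@H]1O[C@H]2C3=C(C(=O)[C@@H]4O[C@@H]4[C@H]3O[Si](C)(C)C(C)(C)C)[C@@H]1[C@H]1C3=C([C@H](O[Si](C)(C)C(C)(C)C)[C@H]4O[C@H]4C3=O)[C@@H]2O[C@@H]1C | intermediate
22 | epoxytwinol A | C[C@H]1O[C@H]2C3=C(C(=O)[C@@H]4O[C@@H]4[C@H]3O)[C@@H]1[C@H]1C3=C([C@H](O)[C@H]4O[C@H]4C3=O)[C@@H]2O[C@@H]1C | target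

**Step count.** 14 steps in total; the longest linear sequence is 13 steps (steps 1–4 and 6–14 from 1), with step 5 as a one-step branch.

**Steps most likely to fail**

1. Step 6 (key step). The diene may add to the two alkyne units with little facial discrimination, so that the wanted C2-symmetric isomer is accompanied by ring diastereomers, and slow cycloaddition would let the adduct eliminate acetic acid or silanol. Fallback: replace substrate control by catalyst control. Setting out from 8 and 11, the cycloaddition would be run in CH2Cl2 at −78 °C under a chiral cationic oxazaborolidinium Lewis acid (from α,α-diphenylprolinol, o-tolylboronic acid and HNTf2, in the enantiomer matched to the spine). Chiral boron Lewis acids are known to make Diels–Alder additions of acetylenic aldehydes face-selective by shielding one approach to the coordinated formyl group, and the low temperature also removes the aromatisation problem. The product would be 12 itself, so the fallback returns to the route at 12 and makes no new compound (F0).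

2. Step 13. Closure of the eight-membered ring may be too slow, so that the second dienol ether is brominated as well, the oxocarbenium ion loses a proton to a 2H-pyran, or bonding takes place at a fully substituted carbon. Fallback: a one-electron in place of a two-electron coupling. Setting out from 19, oxidation with (NH4)2Ce(NO3)6 (tetravalent cerium) and NaHCO3 in MeCN/EtCN at −40 °C would generate the radical cation of one silyl dienol ether, to be trapped by the second. This is the known oxidative coupling of bis(silyl enol ethers), and after loss of both trimethylsilyl groups it would lead directly to 21, where it returns to the route, without a brominated intermediate and without a new compound (F0).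

3. Step 1. The open-chain chelate may dimerise with low diastereoselectivity, proton transfer may lower conversion, and the product may lactonise. Fallback: a cyclic chiral enolate. Setting out from 1, saponification would give (R)-3-hydroxybutanoic acid F1, which would be condensed with pivalaldehyde under acid catalysis to the cis acetal (2R,6R)-2-tert-butyl-6-methyl-1,3-dioxan-4-one F2. Its lithium enolate (LiN(i-Pr)2, THF, −78 °C), which is known to take up electrophiles trans to the C6 methyl group, would be dimerised with the same copper carboxylate to the 5,5′-bis-dioxanone F3. Acid methanolysis (HCl, MeOH) would open both acetals and give 3, where the fallback returns to the route.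

**Further compounds**

F0 | step 6 | none | none
F0 | step 13 | none | none
F1 | step 1 | (R)-3-hydroxybutanoic acid | C[C@@H](O)CC(O)=O
F2 | step 1 | (2R,6R)-2-tert-butyl-6-methyl-1,3-dioxan-4-one | C[C@@H]1CC(=O)O[C@H](C(C)(C)C)O1
F3 | step 1 | (2R,2′R,5R,5′R,6R,6′R)-2,2′-di-tert-butyl-6,6′-dimethyl-5,5′-bi(1,3-dioxane)-4,4′-dione | CC(C)(C)[C@H]1OC(=O)[C@@H]([C@@H](C)O1)[C@@H]2[C@@H](C)O[C@@H](C(C)(C)C)OC2=O
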